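**Assumption (one line):** Luche reduction of (R)-carvone gives cis-carveol, (1R,5R), as the major isomer, and both C7 epimers from the macrocyclisation converge in the acid step.

## Retrosynthetic overview
1. Target ← oxidation of the C17 allylic alcohol (MnO2, then Pinnick) ← acid-promoted 4,7-cycloetherification of a macrocyclic allylic C7 alcohol, which sets the cis-2,5-THF and C7 last.
2. The 14-membered ring is closed by an intramolecular NHK reaction (C7 aldehyde + C8 vinyl iodide).
3. The acyclic precursor is made by coupling an iodide from (R)-carvone (C1–C4, C13–C14) to a dioxolanone from (S)-lactic acid (C12), then chelation-controlled reduction (C11).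
4. The carvone ring is opened by ozonolysis (a 1,3-dipolar cycloaddition of O3 followed by cycloreversion). A chelation-controlled Grignard addition then sets C4 next to C3.

## Route

**Step 1**
Reactants: 1 (R)-carvone
Product: 2 cis-carveol, (1R,5R)
Conditions: NaBH4, CeCl3·7H2O, MeOH, −15 °C
Reagents that add atoms: none
Why: Luche 1,2-reduction delivers hydride axially to give the equatorial alcohol cis to the isopropenyl group, which sets C3 (R) relative to C1 (R); this is a substrate-controlled reduction.

**Step 2**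
Reactants: 2
Product: 3 (3R,5S)-3-hydroxy-7,7-dimethoxy-5-(prop-1-en-2-yl)heptan-2-one
Conditions: O3 (1.0 equiv), CH2Cl2/MeOH 3:1, −78 °C; then Me2S, PPTS (cat.), rt
Reagents that add atoms: ozone O=[O+][O-] (carbonyl oxygens); methanol CO (the two OMe groups)
Why: O3 adds as a 1,3-dipole to the more electron-rich trisubstituted ring alkene in preference to the isopropenyl group. Cycloreversion and MeOH trapping open the carbocycle to an α-hydroxy methyl ketone and a masked aldehyde, with C1 and C3 untouched.

**Step 3**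
Reactants: 3 + 4 2-(1,3-dioxolan-2-yl)ethylmagnesium bromide (3 equiv)
Product: 5, the C3/C4 diol with C3 (R) and C4 (R); C13 dimethyl acetal and C7 dioxolane intact
Conditions: THF, −78 → 0 °C
Reagents that add atoms: none (Grignard 4 is the reactant)
Why: The Mg alkoxide and ketone form a five-membered chelate (Cram-chelate addition). The alkyl group attacks anti to the C2 chain, giving the (3R,4R) relationship of the target.

**Step 4**
Reactants: 5
Product: 6, as 5 with the isopropenyl CH3 oxidised to CH2OH (C17)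
Conditions: SeO2 (0.2 equiv), TBHP, CH2Cl2, rt
Reagents that add atoms: SeO2 O=[Se]=O; TBHP CC(C)(C)OO
Why: Allylic oxidation runs by an ene reaction followed by a [2,3]-sigmatropic shift of the allylseleninic ester. It occurs at the methyl, and 5 has no other alkene.

**Step 5**
Reactants: 6
Product: 7, with C17-OTBS and C3-OTBS and C4-OH free
Conditions: TBSCl (2.5 equiv), imidazole, DMF, rt
Reagents that add atoms: TBSCl CC(C)(C)[Si](C)(C)Cl
Why: The primary and secondary hydroxyls silylate; the tertiary C4-OH is too hindered.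

**Step 6**
Reactants: 7
Product: 8, as 7 plus C4-OTES
Conditions: TESOTf, 2,6-lutidine, CH2Cl2, −78 °C
Reagents that add atoms: TESOTf CC[Si](CC)(CC)OS(=O)(=O)C(F)(F)F
Why: Protecting C4-OH prevents enolate quenching in Step 11 and can later be removed selectively with HF·py.

**Step 7**
Reactants: 8
Product: 9, the C13 aldehyde with the C7 dioxolane retained
Conditions: PPTS (0.3 equiv), acetone/H2O 10:1, 45 °C
Reagents that add atoms: water O (aldehyde oxygen)
Why: The acyclic dimethyl acetal hydrolyses much faster than the dioxolane, and no stereocentre is α to the aldehyde.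

**Step 8**
Reactants: 9
Product: 10, the C13 primary alcohol
Conditions: NaBH4, MeOH, 0 °C
Reagents that add atoms: none
Why: Simple aldehyde reduction.

**Step 9**
Reactants: 10
Product: 11, the C13 primary iodide
Conditions: I2, PPh3, imidazole, CH2Cl2, 0 °C
Reagents that add atoms: I2 II
Why: Appel-type SN2 iodination at an unhindered CH2; the silyl ethers and alkene are inert.

**Step 10**
Reactants: 12 (S)-lactic acid + 13 pivalaldehyde
Product: 14 (2S,5S)-2-tert-butyl-5-methyl-1,3-dioxolan-4-one
Conditions: TsOH (cat.), pentane, Dean–Stark, reflux; crystallise the cis isomer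
Reagents that add atoms: none (13 is the reactant)
Why: Acetalisation gives the cis acetal, and C5 keeps the configuration of (S)-lactic acid for self-regenerating alkylation.

**Step 11**
Reactants: 14 + 11
Product: 15 (2S,5R)-dioxolanone alkylated at C5 by the C13 chain (this is C12, R)
Conditions: LDA, THF, −78 °C; then 11, DMPU, −78 → −30 °C
Reagents that add atoms: none
Why: The enolate is alkylated trans to t-Bu, so the new bond replaces the former C–H and C12 is formed as (R); this is the chiral-pool quaternary-centre formation.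

**Step 12**
Reactants: 15
Product: 16, the C11 methyl ketone with a free tertiary C12-OH
Conditions: MeLi (1.05 equiv), THF, −78 °C, cold NH4Cl quench
Reagents that add atoms: MeLi [Li]C (becomes C10)
Why: A single addition gives a stable tetrahedral adduct that collapses on work-up to the methyl ketone and releases pivalaldehyde; C12 is untouched.

**Step 13**
Reactants: 16 + 17 2,3-dibromopropene
Product: 18, the vinyl-bromide ketone (C10–C9 bond formed)
Conditions: LDA (2.3 equiv), THF, −78 → −20 °C
Reagents that add atoms: none (17 is the reactant)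
Why: With C12 quaternary, the only enolisable site is the methyl, so the alkoxide/enolate dianion alkylates regiospecifically at CH2Br.

**Step 14**
Reactants: 18
Product: 19, the diol with C11 (S) and C12 (R)
Conditions: Zn(BH4)2, Et2O, −20 °C
Reagents that add atoms: none
Why: Zn chelates the C11 carbonyl and the free C12-OH; hydride enters anti to the C13 chain (syn to Me), giving C11 (S) by chelation-controlled reduction.

**Step 15**
Reactants: 19
Product: 20, the C11 acetate
Conditions: Ac2O, pyridine, CH2Cl2, rt (no DMAP)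
Reagents that add atoms: Ac2O CC(=O)OC(C)=O
Why: Only the secondary C11-OH acylates; the tertiary alcohols do not.

**Step 16**
Reactants: 20
Product: 21, the vinyl iodide
Conditions: CuI (10 mol%), N,N'-dimethylethylenediamine (20 mol%), NaI, dioxane, 110 °C
Reagents that add atoms: NaI [Na+].[I-]
Why: Cu-catalysed halogen exchange converts the vinyl bromide to the iodide required for Cr/Ni insertion.

**Step 17**
Reactants: 21
Product: 22, the C7 aldehyde
Conditions: I2 (10 mol%), acetone, rt
Reagents that add atoms: none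
Why: Neutral trans-acetalisation removes the dioxolane and leaves the TBS, TES, acetate and vinyl iodide intact.

**Step 18**
Reactants: 22
Product: 23, the 14-membered macrocycle with C7-OH (epimeric mixture)
Conditions: CrCl2 (10 equiv), NiCl2 (cat.), DMSO, rt, ≈3 mM (slow addition)
Reagents that add atoms: none
Why: Intramolecular Nozaki–Hiyama–Kishi addition of the vinylchromium to the aldehyde closes the ring and creates the exocyclic C8=C19; the C7 stereochemistry is deliberately left open.

**Step 19**
Reactants: 23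
Product: 24, the macrocycle with free C4-OH (C3-OTBS and C17-OTBS intact)
Conditions: HF·pyridine, THF/pyridine, 0 °C
Reagents that add atoms: none
Why: TES on the tertiary oxygen is cleaved much faster than the TBS ethers.

**Step 20**
Reactants: 24
Product: 25, the 4,7-epoxy (THF) macrocycle with C7 (S)
Conditions: CSA (0.1 equiv), CH2Cl2, 0 °C → rt
Reagents that add atoms: none
Why: Reversible ionisation of the allylic C7–OH (both epimers converge) is followed by 5-exo capture by C4-OH, whose C–O bond and configuration are retained; the thermodynamically preferred cis-2,5-THF has C3 and C8 cis, the relative configuration of the target.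

**Step 21**
Reactants: 25
Product: 26, the macrocycle with free C3-OH and C17-OH
Conditions: HF·pyridine (excess), THF/pyridine, rt
Reagents that add atoms: none
Why: Buffered fluoride removes both TBS ethers without touching the C11 acetate.

**Step 22**
Reactants: 26
Product: 27, the α-methylene aldehyde
Conditions: MnO2 (20 equiv), CH2Cl2, rt
Reagents that add atoms: none
Why: MnO2 selectively oxidises the primary allylic alcohol; the non-allylic C3-OH and tertiary C12-OH are inert.

**Step 23**
Reactants: 27
Product: 28, the target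
Conditions: NaClO2, NaH2PO4, 2-methyl-2-butene, t-BuOH/H2O, rt
Reagents that add atoms: NaClO2 [Na+].[O-]Cl=O
Why: Pinnick oxidation gives the acrylic acid, and the scavenger protects the two 1,1-disubstituted alkenes.

## Compound list
1 | (R)-carvone | CC(=C)[C@@H]1CC=C(C)C(=O)C1 | starting material
2 | cis-(1R,5R)-carveol | CC(=C)[C@@H]1CC=C(C)[C@H](O)C1 | intermediate
3 | (3R,5S)-3-hydroxy-7,7-dimethoxy-5-(prop-1-en-2-yl)heptan-2-one | CC(=O)[C@H](O)C[C@@H](CC(OC)OC)C(C)=C | intermediate
4 | 2-(1,3-dioxolan-2-yl)ethylmagnesium bromide | Br[Mg]CCC1OCCO1 | starting material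
5 | C3/C4 diol adduct (C13 dimethyl acetal, C7 dioxolane) | C=C(C)[C@H](CC(OC)OC)C[C@@H](O)[C@](C)(O)CCC1OCCO1 | intermediate
6 | 5 with C17-OH | OCC(=C)[C@H](CC(OC)OC)C[C@@H](O)[C@](C)(O)CCC1OCCO1 | intermediate
7 | C17-OTBS, C3-OTBS, C4-OH | C[Si](C)(C(C)(C)C)OCC(=C)[C@H](CC(OC)OC)C[C@@H](O[Si](C)(C)C(C)(C)C)[C@](C)(O)CCC1OCCO1 | intermediate
8 | 7 plus C4-OTES | C[Si](C)(C(C)(C)C)OCC(=C)[C@H](CC(OC)OC)C[C@@H](O[Si](C)(C)C(C)(C)C)[C@](C)(O[Si](CC)(CC)CC)CCC1OCCO1 | intermediate
9 | C13 aldehyde | O=CC[C@@H](C(=C)CO[Si](C)(C)C(C)(C)C)C[C@@H](O[Si](C)(C)C(C)(C)C)[C@](C)(O[Si](CC)(CC)CC)CCC1OCCO1 | intermediate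
10 | C13 alcohol | OCC[C@@H](C(=C)CO[Si](C)(C)C(C)(C)C)C[C@@H](O[Si](C)(C)C(C)(C)C)[C@](C)(O[Si](CC)(CC)CC)CCC1OCCO1 | intermediate
11 | C13 iodide | ICC[C@@H](C(=C)CO[Si](C)(C)C(C)(C)C)C[C@@H](O[Si](C)(C)C(C)(C)C)[C@](C)(O[Si](CC)(CC)CC)CCC1OCCO1 | intermediate
12 | (S)-lactic acid | C[C@H](O)C(=O)O | starting material
13 | pivalaldehyde | CC(C)(C)C=O | starting material
14 | (2S,5S)-2-tert-butyl-5-methyl-1,3-dioxolan-4-one | C[C@@H]1O[C@H](C(C)(C)C)OC1=O | intermediate
15 | alkylated dioxolanone (C12 R) | C[C@]1(CC[C@@H](C(=C)CO[Si](C)(C)C(C)(C)C)C[C@@H](O[Si](C)(C)C(C)(C)C)[C@](C)(O[Si](CC)(CC)CC)CCC2OCCO2)O[C@H](C(C)(C)C)OC1=O | intermediate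
16 | C11 methyl ketone, C12-OH | CC(=O)[C@](C)(O)CC[C@@H](C(=C)CO[Si](C)(C)C(C)(C)C)C[C@@H](O[Si](C)(C)C(C)(C)C)[C@](C)(O[Si](CC)(CC)CC)CCC1OCCO1 | intermediate
17 | 2,3-dibromopropene | C=C(Br)CBr | starting material
18 | vinyl-bromide ketone | C=C(Br)CCC(=O)[C@](C)(O)CC[C@@H](C(=C)CO[Si](C)(C)C(C)(C)C)C[C@@H](O[Si](C)(C)C(C)(C)C)[C@](C)(O[Si](CC)(CC)CC)CCC1OCCO1 | intermediate
19 | C11/C12 diol (11S,12R) | C=C(Br)CC[C@H](O)[C@](C)(O)CC[C@@H](C(=C)CO[Si](C)(C)C(C)(C)C)C[C@@H](O[Si](C)(C)C(C)(C)C)[C@](C)(O[Si](CC)(CC)CC)CCC1OCCO1 | intermediate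
20 | C11 acetate | C=C(Br)CC[C@H](OC(C)=O)[C@](C)(O)CC[C@@H](C(=C)CO[Si](C)(C)C(C)(C)C)C[C@@H](O[Si](C)(C)C(C)(C)C)[C@](C)(O[Si](CC)(CC)CC)CCC1OCCO1 | intermediate
21 | vinyl iodide | C=C(I)CC[C@H](OC(C)=O)[C@](C)(O)CC[C@@H](C(=C)CO[Si](C)(C)C(C)(C)C)C[C@@H](O[Si](C)(C)C(C)(C)C)[C@](C)(O[Si](CC)(CC)CC)CCC1OCCO1 | intermediate
22 | C7 aldehyde | C=C(I)CC[C@H](OC(C)=O)[C@](C)(O)CC[C@@H](C(=C)CO[Si](C)(C)C(C)(C)C)C[C@@H](O[Si](C)(C)C(C)(C)C)[C@](C)(O[Si](CC)(CC)CC)CCC=O | intermediate
23 | macrocycle with C7-OH (C7 undefined) | C=C(CO[Si](C)(C)C(C)(C)C)[C@@H]1CC[C@@](C)(O)[C@@H](OC(C)=O)CCC(=C)C(O)CC[C@@](C)(O[Si](CC)(CC)CC)[C@H](O[Si](C)(C)C(C)(C)C)C1 | intermediate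
24 | macrocycle with free C4-OH | C=C(CO[Si](C)(C)C(C)(C)C)[C@@H]1CC[C@@](C)(O)[C@@H](OC(C)=O)CCC(=C)C(O)CC[C@@](C)(O)[C@H](O[Si](C)(C)C(C)(C)C)C1 | intermediate
25 | THF macrocycle, TBS ethers | C=C(CO[Si](C)(C)C(C)(C)C)[C@@H]1CC[C@@](C)(O)[C@@H](OC(C)=O)CCC(=C)[C@@H]2CC[C@@](C)(O2)[C@H](O[Si](C)(C)C(C)(C)C)C1 | intermediate
26 | C3/C17 diol | C=C(CO)[C@@H]1CC[C@@](C)(O)[C@@H](OC(C)=O)CCC(=C)[C@@H]2CC[C@@](C)(O2)[C@H](O)C1 | intermediate
27 | enal | C=C(C=O)[C@@H]1CC[C@@](C)(O)[C@@H](OC(C)=O)CCC(=C)[C@@H]2CC[C@@](C)(O2)[C@H](O)C1 | intermediate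
28 | target | C=C(C(=O)O)[C@@H]1CC[C@@](C)(O)[C@@H](OC(C)=O)CCC(=C)[C@@H]2CC[C@@](C)(O2)[C@H](O)C1 | target

**Total steps:** 23. **Longest linear sequence:** 22 steps (carvone → 28; the dioxolanone preparation is a side branch).

**Three steps most likely to fail:**
1. **Step 20, cycloetherification.** The C3-OH is protected at this point, but acid could still give elimination, THP-type products or the wrong 2,5-stereochemistry. Fallback: separate the two C7 epimers from Step 18, mesylate the one with the correct configuration and close with KHMDS by SN2 with inversion at C7, so the THF stereochemistry no longer depends on thermodynamic control.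
2. **Step 18, NHK macrocyclisation.** Oligomerisation, low yield, or a competing hydroxy-aldehyde lactol may intervene. Fallback: close the ring by a different bond, namely an intramolecular Pd(0) allylic alkylation of a C10 sulfone onto a C9 2-substituted allyl carbonate, followed by desulfonylation.
3. **Step 11, dioxolanone alkylation.** The Seebach-type enolate reacts poorly with a hindered, unactivated primary iodide. Fallback: aldol addition of the same enolate to aldehyde 9 (the C13 aldehyde), then Barton–McCombie deoxygenation of the C13 alcohol; the C13 stereocentre is irrelevant because it is removed.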